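**Plan** (target numbering, used for all intermediates: lactone O1, C2(=O), C3=C4, C5(OH), C6; side chain C7(OH), C8(O-cinnamoyl)Ph)
- Retrosynthetic cuts, in order: C4–C5 (ring closure), the O1–C2 acyl bond (to (Z)-3-iodoacrylic acid), the O8–cinnamoyl bond together with the C6–H bond (Evans–Tishchenko reduction), and C7–C8 (aldol).
- Enabling feature: the ring ester O1–C2(=O)–C3=C4 is a built-in tether that holds a cis-β-metallated acrylate on the C6 oxygen next to C5, and C5 is a secondary carbinol attached to the alkenyl carbon C4. An ester-tethered alkenylchromium/aldehyde addition therefore makes the dihydropyranone ring, the Z-enoate and the free 5-OH in one event.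
- Forward order: the C5–C8 chain is joined first ((R)-proline aldol of 2,2-dimethyl-1,3-dioxan-5-one with benzaldehyde), then O8 and O6 are acylated, and the only ring of the target is closed last, giving the target directly.
- Temporary ring: the acetonide 1,3-dioxane across O5/O7 is not in the target. It locks the enamine and the chair for C6 reduction, and masks O5 and O7 while O8 and O6 receive their different acyl groups. It is hydrolysed before the primary-selective oxidation.
- Stereochemistry: C7 and C8 from the catalyst (anti aldol); C6 from 1,3-anti hydride delivery followed by SN2 inversion; C5 from C6 in the ring-closing transition state (5,6-trans).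

Key step: step 6

Remark: compounds 1, 2, 4 and 7 and (R)-proline are taken as commercial.

**Step 1**
Reactants: 1 2,2-dimethyl-1,3-dioxan-5-one; 2 benzaldehyde
Product: 3 (4R)-4-[(R)-hydroxy(phenyl)methyl]-2,2-dimethyl-1,3-dioxan-5-one
Conditions: (R)-proline (30 mol%), DMF, 4 °C, 3 d
Reagents that add atoms: benzaldehyde (2), O=Cc1ccccc1
Why: Proline-catalysed enamine aldol reaction, in which the ring-locked (E)-enamine of 1 and the hydrogen bond from the catalyst carboxylic acid to the aldehyde give the anti adduct, and the (R)-catalyst sets both new centres (C7 and C8) as 4R,1'R.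

**Step 2**
Reactants: 3 (4R)-4-[(R)-hydroxy(phenyl)methyl]-2,2-dimethyl-1,3-dioxan-5-one; 4 (E)-cinnamaldehyde
Product: 6 (R)-[(4S,5R)-5-hydroxy-2,2-dimethyl-1,3-dioxan-4-yl](phenyl)methyl (2E)-3-phenylprop-2-enoate, via samarium-bound hemiacetal 5 (not isolated)
Conditions: 4 (5 equiv), SmI2 (30 mol%), THF, −10 °C, dark; then aq. NaHCO3
Reagents that add atoms: (E)-cinnamaldehyde (4), O=C/C=C/c1ccccc1
Why: Evans–Tishchenko reduction, in which hemiacetal 5 on trivalent samarium passes its hydride to the C6 ketone through a six-membered chair with phenyl equatorial; this is the equatorial face of the dioxanone, so the 1,3-anti, ring-cis (axial) alcohol should form while the oxidised hemiacetal carbon stays on O8 as the cinnamate.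

**Step 3**
Reactants: 6 (R)-[(4S,5R)-5-hydroxy-2,2-dimethyl-1,3-dioxan-4-yl](phenyl)methyl (2E)-3-phenylprop-2-enoate; 7 (2Z)-3-iodoprop-2-enoic acid
Product: 8 (4R,5S)-2,2-dimethyl-4-[(R)-phenyl{[(2E)-3-phenylprop-2-enoyl]oxy}methyl]-1,3-dioxan-5-yl (2Z)-3-iodoprop-2-enoate
Conditions: PPh3, DIAD (betaine preformed), 7 (1.5 equiv), toluene, 0 °C → rt
Reagents that add atoms: (2Z)-3-iodoprop-2-enoic acid (7), OC(=O)/C=C\I
Why: Mitsunobu esterification, in which the carboxylate of the fairly acidic 7 displaces the axial alkoxyphosphonium with inversion at C6, turning the ring-cis alcohol into the trans configuration of the target and installing the Z-iodoacrylate without a nucleophilic amine that could isomerise it.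

**Step 4**
Reactants: 8 (4R,5S)-2,2-dimethyl-4-[(R)-phenyl{[(2E)-3-phenylprop-2-enoyl]oxy}methyl]-1,3-dioxan-5-yl (2Z)-3-iodoprop-2-enoate
Product: 9 (1R,2R,3S)-2,4-dihydroxy-3-{[(2Z)-3-iodoprop-2-enoyl]oxy}-1-phenylbutyl (2E)-3-phenylprop-2-enoate
Conditions: AcOH/H2O (4:1), 40 °C
Reagents that add atoms: none
Why: Acid-catalysed ketal hydrolysis removes the temporary dioxane ring far faster than either secondary ester is cleaved, and the weakly acidic medium avoids base-promoted acyl migration to the freed hydroxyls.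

**Step 5**
Reactants: 9 (1R,2R,3S)-2,4-dihydroxy-3-{[(2Z)-3-iodoprop-2-enoyl]oxy}-1-phenylbutyl (2E)-3-phenylprop-2-enoate
Product: 10 (1R,2R,3R)-2-hydroxy-3-{[(2Z)-3-iodoprop-2-enoyl]oxy}-4-oxo-1-phenylbutyl (2E)-3-phenylprop-2-enoate
Conditions: TEMPO (10 mol%), PhI(OAc)2 (1.2 equiv), CH2Cl2, rt; used directly
Reagents that add atoms: none
Why: Oxoammonium (TEMPO) oxidation is selective for the primary C5 alcohol over the hindered secondary C7 alcohol, stops at the aldehyde, and is non-basic so the α-acyloxy centre C6 should not epimerise.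

**Step 6**
Reactants: 10 (1R,2R,3R)-2-hydroxy-3-{[(2Z)-3-iodoprop-2-enoyl]oxy}-4-oxo-1-phenylbutyl (2E)-3-phenylprop-2-enoate
Product: 12 (1R,2R)-2-hydroxy-2-[(2S,3S)-3-hydroxy-6-oxo-3,6-dihydro-2H-pyran-2-yl]-1-phenylethyl (2E)-3-phenylprop-2-enoate, via (Z)-alkenylchromium dichloride 11 (not isolated)
Conditions: CrCl2 (10 equiv), NiCl2 (2 mol%), degassed DMF, rt, slow addition of 10 to 2 mM; aq. NH4Cl
Reagents that add atoms: none
Why: Zerovalent nickel (formed from NiCl2 by CrCl2) inserts into the alkenyl C4–I bond of 10 and passes the alkenyl group to chromium with retention, giving the (Z)-alkenylchromium dichloride 11 (trivalent chromium), whose C4–Cr bond adds to the C5 aldehyde held in reach by the ester O1–C2(=O); work-up frees the 5-OH. The closest known reaction type is the intramolecular Nozaki–Hiyama–Kishi alkenyl iodide–aldehyde cyclisation, together with the intermolecular addition of (Z)-3-iodoacrylates to aldehydes. The dihydropyranone ring closes in the 6-exo-trig mode (the aldehyde C=O stays outside the ring), and the Z geometry of C3=C4 is carried over from 7. The one new stereocentre, C5, is controlled by C6: in the half-chair transition state the C7 chain is pseudo-equatorial and the chromium-bound aldehyde oxygen points outward, anti to the C6–O1 bond (the dipole-minimised, sterically open arrangement), so the 5,6-trans isomer (5S) should form. The step needs chemoselectivity (only the alkenyl iodide and the aldehyde react; the esters, the cinnamate alkene and the free 7-OH are inert to organochromium reagents) and ring closure ahead of oligomerisation, which high dilution with slow addition should secure while 11 lives long enough to reach the s-cis ester rotamer required for closure.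

**Compound list**
1 | 2,2-dimethyl-1,3-dioxan-5-one | CC1(C)OCC(=O)CO1 | starting material
2 | benzaldehyde | O=Cc1ccccc1 | starting material
3 | (4R)-4-[(R)-hydroxy(phenyl)methyl]-2,2-dimethyl-1,3-dioxan-5-one | O=C1COC(C)(C)O[C@@H]1[C@H](O)c1ccccc1 | intermediate
4 | (E)-cinnamaldehyde | O=C/C=C/c1ccccc1 | starting material
5 | hemiacetal of 3 and 4, bound to trivalent samarium through the hemiacetal oxygen (drawn as the free hemiacetal) | O=C1COC(C)(C)O[C@@H]1[C@H](OC(O)/C=C/c1ccccc1)c1ccccc1 | intermediate
6 | (R)-[(4S,5R)-5-hydroxy-2,2-dimethyl-1,3-dioxan-4-yl](phenyl)methyl (2E)-3-phenylprop-2-enoate | CC1(C)OC[C@@H](O)[C@@H]([C@H](OC(=O)/C=C/c2ccccc2)c2ccccc2)O1 | intermediate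
7 | (2Z)-3-iodoprop-2-enoic acid | OC(=O)/C=C\I | starting material
8 | (4R,5S)-2,2-dimethyl-4-[(R)-phenyl{[(2E)-3-phenylprop-2-enoyl]oxy}methyl]-1,3-dioxan-5-yl (2Z)-3-iodoprop-2-enoate | CC1(C)OC[C@H](OC(=O)/C=C\I)[C@@H]([C@H](OC(=O)/C=C/c2ccccc2)c2ccccc2)O1 | intermediate
9 | (1R,2R,3S)-2,4-dihydroxy-3-{[(2Z)-3-iodoprop-2-enoyl]oxy}-1-phenylbutyl (2E)-3-phenylprop-2-enoate | OC[C@H](OC(=O)/C=C\I)[C@H](O)[C@H](OC(=O)/C=C/c1ccccc1)c1ccccc1 | intermediate
10 | (1R,2R,3R)-2-hydroxy-3-{[(2Z)-3-iodoprop-2-enoyl]oxy}-4-oxo-1-phenylbutyl (2E)-3-phenylprop-2-enoate | O=C[C@H](OC(=O)/C=C\I)[C@H](O)[C@H](OC(=O)/C=C/c1ccccc1)c1ccccc1 | intermediate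
11 | (Z)-alkenylchromium dichloride from 10 (C–I replaced by C–CrCl2, trivalent chromium) | O=C[C@H](OC(=O)/C=C\[Cr](Cl)Cl)[C@H](O)[C@H](OC(=O)/C=C/c1ccccc1)c1ccccc1 | intermediate
12 | (1R,2R)-2-hydroxy-2-[(2S,3S)-3-hydroxy-6-oxo-3,6-dihydro-2H-pyran-2-yl]-1-phenylethyl (2E)-3-phenylprop-2-enoate | O=C1C=C[C@H](O)[C@@H]([C@H](O)[C@H](OC(=O)/C=C/c2ccccc2)c2ccccc2)O1 | target

Total step count: 6. Longest linear sequence: 6 steps.

**Steps most likely to fail**

Step 6. The alkenylchromium may be protonated by the free 7-OH or by traces of water before it cyclises. Closure through the less favoured s-cis ester rotamer may be slow enough for intermolecular addition to compete. Facial selectivity at C5 may be poor, and the chromium alkoxide may trigger acyl transfer. The fallback moves the ring closure to C3=C4 by olefin metathesis and sets out from 6. Mitsunobu esterification with acrylic acid (PPh3, DIAD, toluene, 0 °C) would give, with inversion at C6, (4R,5S)-2,2-dimethyl-4-[(R)-phenyl{[(2E)-3-phenylprop-2-enoyl]oxy}methyl]-1,3-dioxan-5-yl prop-2-enoate F1. Aqueous AcOH at 40 °C would remove the acetonide to give (1R,2R,3S)-2,4-dihydroxy-1-phenyl-3-(prop-2-enoyloxy)butyl (2E)-3-phenylprop-2-enoate F2. TEMPO/PhI(OAc)2 in CH2Cl2 would give (1R,2R,3R)-2-hydroxy-4-oxo-1-phenyl-3-(prop-2-enoyloxy)butyl (2E)-3-phenylprop-2-enoate F3. Intermolecular Nozaki–Hiyama–Kishi addition of vinyl bromide (CrCl2, cat. NiCl2, DMF, rt) should give, by dipole-controlled anti addition to the α-acyloxy aldehyde, (1R,2R,3S,4S)-2,4-dihydroxy-1-phenyl-3-(prop-2-enoyloxy)hex-5-en-1-yl (2E)-3-phenylprop-2-enoate F4. Ring-closing metathesis between the acrylate and the vinyl group with the second-generation Grubbs catalyst RuCl2(=CHPh)(H2IMes)(PCy3) (CH2Cl2, 40 °C) comes back to the route at 12.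

Step 3. The cinnamate carbonyl may take part as a neighbouring group (six-membered acyloxonium), giving retention or acyl scrambling. Elimination of the activated axial alcohol or conjugate addition of the phosphine to the iodoacrylate may also compete with the SN2 displacement. The fallback sets C6 directly, without inversion, and sets out from 3. Chelation-controlled Narasaka–Prasad reduction (Et2BOMe, NaBH4, THF/MeOH, −78 °C) should give the 1,3-syn, ring-trans diol (4R,5S)-4-[(R)-hydroxy(phenyl)methyl]-2,2-dimethyl-1,3-dioxan-5-ol F5. Site-selective Steglich esterification of the less hindered ring hydroxyl with 7 (DCC, cat. DMAP, CH2Cl2, −20 °C) would give (4R,5S)-4-[(R)-hydroxy(phenyl)methyl]-2,2-dimethyl-1,3-dioxan-5-yl (2Z)-3-iodoprop-2-enoate F6. Acylation of the remaining benzylic hydroxyl with cinnamoyl chloride and pyridine (CH2Cl2, 0 °C) comes back to the route at 8.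

Step 2. Hydride transfer from the hemiacetal of a conjugated aldehyde may be sluggish. The Lewis-acidic samarium may cause retro-aldol cleavage of 3, and 1,3-acyl migration may follow the reduction.

**Further compounds**
F1 | step 6 | (4R,5S)-2,2-dimethyl-4-[(R)-phenyl{[(2E)-3-phenylprop-2-enoyl]oxy}methyl]-1,3-dioxan-5-yl prop-2-enoate | CC1(C)OC[C@H](OC(=O)C=C)[C@@H]([C@H](OC(=O)/C=C/c2ccccc2)c2ccccc2)O1
F2 | step 6 | (1R,2R,3S)-2,4-dihydroxy-1-phenyl-3-(prop-2-enoyloxy)butyl (2E)-3-phenylprop-2-enoate | OC[C@H](OC(=O)C=C)[C@H](O)[C@H](OC(=O)/C=C/c1ccccc1)c1ccccc1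
F3 | step 6 | (1R,2R,3R)-2-hydroxy-4-oxo-1-phenyl-3-(prop-2-enoyloxy)butyl (2E)-3-phenylprop-2-enoate | O=C[C@H](OC(=O)C=C)[C@H](O)[C@H](OC(=O)/C=C/c1ccccc1)c1ccccc1
F4 | step 6 | (1R,2R,3S,4S)-2,4-dihydroxy-1-phenyl-3-(prop-2-enoyloxy)hex-5-en-1-yl (2E)-3-phenylprop-2-enoate | C=C[C@H](O)[C@H](OC(=O)C=C)[C@H](O)[C@H](OC(=O)/C=C/c1ccccc1)c1ccccc1
F5 | step 3 | (4R,5S)-4-[(R)-hydroxy(phenyl)methyl]-2,2-dimethyl-1,3-dioxan-5-ol | CC1(C)OC[C@H](O)[C@@H]([C@H](O)c2ccccc2)O1
F6 | step 3 | (4R,5S)-4-[(R)-hydroxy(phenyl)methyl]-2,2-dimethyl-1,3-dioxan-5-yl (2Z)-3-iodoprop-2-enoate | CC1(C)OC[C@H](OC(=O)/C=C\I)[C@@H]([C@H](O)c2ccccc2)O1
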